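Read these flasks by one concentration, that of G in solution, which I take to set the pace of each step that consumes G, so that at a steady level those steps run pseudo-first-order.

| setting | winter | larch | cedar | alder |
|---|---|---|---|---|
| D | 0.050 M | 0.10 M | 0.10 M | 0.10 M |
| G | 3.2 mM (held) | 3.2 mM (held) | 3.2 mM (held) | 3.2 mM (held) |
| temperature | 25 °C |  | 25 °C | 10 °C |
| remark | run made earlier | at 25 °C until 30 min, from then on at 10 °C |  |  |
| time |  | 1.0 h | 1.0 h | 1.0 h |

- winter (time / min: Z / %, D / %): 1.33: 2.4, 83.9; 2.00: 5.5, 77.1; 3.00: 13.2, 66.7; 5.00: 26.5, 50.7; 8.00: 47.3, 32.1; 12.0: 67.8, 15.6; 20.0: 86.6, 3.3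

(scatter of a reading: 0.5 percentage points)

- what was read earlier has a scatter of 0.5 percentage points, one standard deviation
- at the start none of G is in solution
- the earlier runs do not show what temperature does; that part of a forecast is a guess

- the best flask by amount of Z, in percent of the D charged; "all alike" if 1.5 percentage points covers them all (larch / cedar / alder / all alike)
- amount of Z at the end, in percent of the D charged, larch
- amount of Z at the end, in percent of the D charged, cedar
- amount of Z at the end, in percent of the D charged, alder

I start with the main steps alone, D passing through some intermediate to Z while G in solution stands near its limit of 3.2 mM. The tail of the winter run reads a constant for D of 0.190 min⁻¹, which gives 11.4 time constants in cedar's 60 min, so this picture carries the whole charge to Z.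

Now I add the crossing of G into solution. The first winter readings give only 0.137 min⁻¹, slower than the tail, and I read that as G in solution standing at 72.5% of its limit under early demand. That makes the shortfall over the level 0.380, and I let it grow with the charge, so twice the D of the winter run puts cedar's level at 56.8%. Even held that low, I reckon cedar's D at 3.93% of the charge by 30 min and 0.156% by 60 min. With no leak yet in this picture, the hold-up moves the timing of Z and not its final amount, and I let larch, cooled at 30 min, read as cedar.

Last comes the leak. At its final reading the winter run still lacks 10.1% of the charge, some perhaps still intermediate, and I treat this as a first-order escape racing the step that takes up G. The leak odds, the share lost over the share reaching Z, are then 0.112, and they should rise as the level falls. For cedar and larch that gives odds of 0.143 and Z at 87.5%. Temperature is unread, so for alder I guess the same odds.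

The forecast says 91% for larch, 91% for cedar, 89.5% for alder and all alike, holding that “the plateau is about 91–92%”, higher than my figure.

The flasks give 86.0% in larch, 86.2% in cedar and 89.9% in alder, so alder is best, and my guess of unchanged odds parts from the flask there, by 3.7 percentage points over cedar.

    L + X → Z + J (k = 3.34 M⁻¹ s⁻¹, Ea = 59.0 kJ mol⁻¹)
    E ⇌ J, rate k2*(cs2 - [J]) while solid is left; crystals form when [J] > cs2 (solubility = 0.0650 M, k = 0.0703 s⁻¹)
    D + L → X + J (k = 1.24 M⁻¹ s⁻¹, Ea = 58.0 kJ mol⁻¹)
    G ⇌ L, rate k4*(csat - [L]) (kL = 0.0962 s⁻¹)
    X → Q (k = 9.06 × 10⁻⁴ s⁻¹, Ea = 90.0 kJ mol⁻¹)
    (constants at 25 °C)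

The leak is X turning into Q, and cedar ends with odds of Q over Z at 0.161 against my 0.143. The neighbouring flask is cedar with 2.50 times the charge of D. The same reckoning puts its level at 34.5%, its odds at 0.236 and its Z at 80.9%. That flask ends with Z at 79.0% and Q at 20.9% of its charge, odds of 0.265.

The readings come from a simulation with constants of no real substance; noise was put on by code.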